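The central pyranone (ring C) is bonded to ring A through O1 and C4 and to ring B through C2, so three achiral partners can supply it: an ortho-iodophenol (ring A with O1), carbon monoxide (C4) and an arylacetylene (C2, C3 and ring B). A single palladium-catalysed carbonylative alkynylation–cyclisation makes the C4a–C4, C4–C3 and O1–C2 bonds and closes ring C, giving a flavone that already bears all three prenyl groups. The partners are 6-iodo-3-(methoxymethoxy)-2-prenylphenol and 4-(methoxymethoxy)-3,5-diprenylphenylacetylene. Stereochemistry comes afterwards: enantioselective copper hydride reduction sets C2, enolate hydroxylation sets C3 trans to it, and acid removes the MOM groups.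

Key step: step 9

Remark: the SMILES encodes the (2R,3R) trans-dihydroflavonol; the same spatial arrangement at C2 is called (2S) at the flavanone stage because the CIP ranking of C3 and the aryl carbon changes once C3 carries oxygen. The ligand antipode in step 10 is assigned by analogy with cyclic β-substituted enones and would be exchanged if a first run showed the opposite sense.

Abbreviations: prenyl = 3-methylbut-2-en-1-yl; MOM = methoxymethyl.

Step 1
Reactants: 1 resorcinol
Product: 2 3-(methoxymethoxy)phenol
Conditions: NaH (1.0 equiv), MOMCl (1.0 equiv), DMF, 0 °C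
Reagents that add atoms: chloromethyl methyl ether (MOMCl), COCCl
Why: Williamson-type O-alkylation of the monophenoxide of a symmetric diol should give the mono-MOM ether, with the bis-ether and unreacted resorcinol easily separated and recycled.

Step 2
Reactants: 2 3-(methoxymethoxy)phenol
Product: 3 2-iodo-5-(methoxymethoxy)phenol
Conditions: I2 (1.0 equiv), NaHCO3, THF/H2O, 0 °C
Reagents that add atoms: iodine, II
Why: Electrophilic aromatic iodination of the phenoxide should occur at the carbon ortho to the free OH and para to the MOM ether, the doubly activated and least hindered site, as 3-alkoxyphenols behave under iodine/bicarbonate, while the buffered medium protects the acetal.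

Step 3
Reactants: 3 2-iodo-5-(methoxymethoxy)phenol; 4 3-chloro-3-methylbut-1-yne
Product: 5 1-iodo-4-(methoxymethoxy)-2-[(2-methylbut-3-yn-2-yl)oxy]benzene
Conditions: DBU, CuCl2·2H2O (1 mol %), MeCN, 0 °C
Reagents that add atoms: 3-chloro-3-methylbut-1-yne (4), CC(C)(Cl)C#C
Why: Copper-catalysed propargylic substitution of the tertiary chloride by the phenoxide is the standard entry to aryl 1,1-dimethylpropargyl ethers, and at 0 °C the aryl iodide and the MOM ether should not be touched.

Step 4
Reactants: 5 1-iodo-4-(methoxymethoxy)-2-[(2-methylbut-3-yn-2-yl)oxy]benzene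
Product: 6 1-iodo-4-(methoxymethoxy)-2-[(2-methylbut-3-en-2-yl)oxy]benzene
Conditions: H2 (1 atm), Pd/CaCO3 poisoned with Pb(OAc)2, quinoline, EtOAc, rt, stopped after one equivalent of H2
Reagents that add atoms: none
Why: Lindlar semi-hydrogenation stops at the terminal alkene on lead-poisoned palladium with quinoline, and without added base hydrogenolysis of the C–I bond should be negligible.

Step 5
Reactants: 6 1-iodo-4-(methoxymethoxy)-2-[(2-methylbut-3-en-2-yl)oxy]benzene
Product: 8 6-iodo-3-(methoxymethoxy)-2-prenylphenol, via ortho-dienone 7 (not isolated)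
Conditions: PhNEt2, 130 °C
Reagents that add atoms: none
Why: In this aromatic Claisen rearrangement ([3,3]-sigmatropic shift) the allyl unit is inverted so that the 1,1-dimethylallyl ether becomes a prenyl group, which can only go to the one ortho carbon not blocked by iodine, and tautomerisation of dienone 7 returns the phenol next to the iodide.

Step 6
Reactants: 9 4-hydroxybenzaldehyde; 10 prenyl bromide (2.5 equiv)
Product: 12 4-hydroxy-3,5-diprenylbenzaldehyde, via monoprenyl aldehyde 11 (not isolated)
Conditions: 10% aq KOH, 0 °C to rt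
Reagents that add atoms: prenyl bromide (10), CC(C)=CCBr
Why: C-alkylation of an ambident phenoxide in water, where hydrogen bonding shields the oxygen, lets the allylic bromide attack the two free ortho carbons in turn (para is blocked by the formyl group); this is a known but modest-yielding reaction, placed at the start where material is cheap.

Step 7
Reactants: 12 4-hydroxy-3,5-diprenylbenzaldehyde
Product: 13 4-(methoxymethoxy)-3,5-diprenylbenzaldehyde
Conditions: NaH, MOMCl, THF/DMF, 0 °C
Reagents that add atoms: chloromethyl methyl ether (MOMCl), COCCl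
Why: In this Williamson-type O-alkylation the small, very electrophilic chloromethyl ether should still reach the phenoxide flanked by two prenyl groups, and the non-enolisable aldehyde tolerates NaH.

Step 8
Reactants: 13 4-(methoxymethoxy)-3,5-diprenylbenzaldehyde
Product: 14 5-ethynyl-2-(methoxymethoxy)-1,3-diprenylbenzene
Conditions: dimethyl (1-diazo-2-oxopropyl)phosphonate, K2CO3, MeOH, rt
Reagents that add atoms: dimethyl (1-diazo-2-oxopropyl)phosphonate, COP(=O)(OC)C(=[N+]=[N-])C(C)=O
Why: In the Seyferth–Gilbert homologation (Ohira–Bestmann variant) methanolysis of the acetyl group releases the diazomethylphosphonate anion, which olefinates the aldehyde and loses nitrogen with a 1,2-hydrogen shift to the terminal alkyne, under carbonate conditions that leave the MOM ether and prenyl groups alone.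

Step 9
Reactants: 8 6-iodo-3-(methoxymethoxy)-2-prenylphenol; 14 5-ethynyl-2-(methoxymethoxy)-1,3-diprenylbenzene (1.2 equiv); 15 carbon monoxide
Product: 18 7-(methoxymethoxy)-2-[4-(methoxymethoxy)-3,5-diprenylphenyl]-8-prenyl-4H-chromen-4-one, via ynone 16 (not isolated), via enaminone 17 (not isolated)
Conditions: PdCl2(PPh3)2 (5 mol %), CO (20 bar), Et2NH, 100–120 °C
Reagents that add atoms: carbon monoxide (15), [C-]#[O+]
Why: Zerovalent palladium, formed in situ from PdCl2(PPh3)2, inserts into the C–I bond of 8, CO insertion gives the aroylpalladium species, and amine-assisted alkynylation with 14 followed by reductive elimination releases the 2'-hydroxy ynone 16 (new C4a–C4 and C4–C3 bonds). Diethylamine then adds to the ynone at C2 to give enaminone 17, whose phenol oxygen attacks the same carbon and expels the amine, forming O1–C2 and closing ring C. The closest known reaction type is the palladium-catalysed carbonylative Sonogashira coupling of ortho-iodophenols with terminal alkynes with in situ cyclisation to flavones, so this is known chemistry applied to a more substituted pair of partners. Ring C closes in the 6-endo mode (6-endo-trig addition–elimination on 17, formally 6-endo-dig on 16), and no stereocentre is created because the product is planar and achiral. Two selectivities are needed: carbonylative over direct alkynylation, which the CO pressure secures, and six- over five-membered closure (flavone over aurone), which the secondary-amine pathway secures by making C2 the only electrophilic carbon, helped by the substrate having a single free phenol ortho to the iodide while O7 and O4' are capped as MOM ethers. Prenyl groups and MOM ethers are spectators under these basic, non-oxidising conditions.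

Step 10
Reactants: 18 7-(methoxymethoxy)-2-[4-(methoxymethoxy)-3,5-diprenylphenyl]-8-prenyl-4H-chromen-4-one
Product: 20 (2S)-7-(methoxymethoxy)-2-[4-(methoxymethoxy)-3,5-diprenylphenyl]-8-prenylchroman-4-one, via silyl enol ether 19 (not isolated)
Conditions: Cu(OAc)2 (5 mol %), (S)-DTBM-SEGPHOS (5.5 mol %), (EtO)2MeSiH (2 equiv), toluene, 0 °C to rt, no alcohol additive; then 1 M HCl, THF, 0 °C
Reagents that add atoms: none
Why: In this asymmetric copper hydride conjugate reduction, known for β-substituted cyclic enones and chromones, the bisphosphine-ligated CuH delivers hydride to the Re face of C2 under ligand control to set the (2S) centre, the carbonyl stays masked as silyl enol ether 19 until acidic work-up so that no 1,2-reduction can follow, and the unactivated trisubstituted prenyl alkenes are inert to CuH.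

Step 11
Reactants: 20 (2S)-7-(methoxymethoxy)-2-[4-(methoxymethoxy)-3,5-diprenylphenyl]-8-prenylchroman-4-one
Product: 22 (2R,3R)-3-hydroxy-7-(methoxymethoxy)-2-[4-(methoxymethoxy)-3,5-diprenylphenyl]-8-prenylchroman-4-one, via sodium enolate 21 (not isolated)
Conditions: NaN(SiMe3)2 (1.1 equiv), THF, −78 °C; 2-(phenylsulfonyl)-3-phenyloxaziridine (1.3 equiv), −78 °C; AcOH quench at −78 °C
Reagents that add atoms: 2-(phenylsulfonyl)-3-phenyloxaziridine, O=S(=O)(c1ccccc1)N1OC1c1ccccc1
Why: In this enolate hydroxylation with an N-sulfonyloxaziridine (Davis oxidation) the kinetic sodium enolate 21, formed and consumed at −78 °C to outrun E1cB opening of ring C, takes oxygen on the face opposite the pseudo-equatorial 2-aryl group, which sets C3 trans to C2 and gives the (2R,3R) isomer, while the oxaziridine does not epoxidise the prenyl alkenes at this temperature.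

Step 12
Reactants: 22 (2R,3R)-3-hydroxy-7-(methoxymethoxy)-2-[4-(methoxymethoxy)-3,5-diprenylphenyl]-8-prenylchroman-4-one
Product: 23 (2R,3R)-3,7-dihydroxy-2-(4-hydroxy-3,5-diprenylphenyl)-8-prenylchroman-4-one (CNP0316331.1)
Conditions: 3 M aq HCl, MeOH, 40 °C, stopped at full conversion
Reagents that add atoms: none
Why: Acid-catalysed methanolysis of the two MOM acetals (acetal exchange) is routinely used on prenylated flavonoids, the trans-dihydroflavonol is the thermodynamically preferred and acid-stable isomer, and the moderate temperature and short time should keep the ortho-prenylphenols from cyclising to chromans.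

Compound list
1 | resorcinol | Oc1cccc(O)c1 | starting material
2 | 3-(methoxymethoxy)phenol | COCOc1cccc(O)c1 | intermediate
3 | 2-iodo-5-(methoxymethoxy)phenol | COCOc1ccc(I)c(O)c1 | intermediate
4 | 3-chloro-3-methylbut-1-yne | CC(C)(Cl)C#C | starting material
5 | 1-iodo-4-(methoxymethoxy)-2-[(2-methylbut-3-yn-2-yl)oxy]benzene | COCOc1ccc(I)c(OC(C)(C)C#C)c1 | intermediate
6 | 1-iodo-4-(methoxymethoxy)-2-[(2-methylbut-3-en-2-yl)oxy]benzene | COCOc1ccc(I)c(OC(C)(C)C=C)c1 | intermediate
7 | 6-iodo-3-(methoxymethoxy)-2-prenylcyclohexa-3,5-dien-1-one (ortho-dienone, racemic, not isolated) | O=C1C(I)=CC=C(OCOC)C1CC=C(C)C | intermediate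
8 | 6-iodo-3-(methoxymethoxy)-2-prenylphenol | Oc1c(I)ccc(OCOC)c1CC=C(C)C | intermediate
9 | 4-hydroxybenzaldehyde | O=Cc1ccc(O)cc1 | starting material
10 | prenyl bromide (1-bromo-3-methylbut-2-ene) | CC(C)=CCBr | starting material
11 | 4-hydroxy-3-prenylbenzaldehyde (not isolated) | O=Cc1ccc(O)c(CC=C(C)C)c1 | intermediate
12 | 4-hydroxy-3,5-diprenylbenzaldehyde | O=Cc1cc(CC=C(C)C)c(O)c(CC=C(C)C)c1 | intermediate
13 | 4-(methoxymethoxy)-3,5-diprenylbenzaldehyde | O=Cc1cc(CC=C(C)C)c(OCOC)c(CC=C(C)C)c1 | intermediate
14 | 5-ethynyl-2-(methoxymethoxy)-1,3-diprenylbenzene | C#Cc1cc(CC=C(C)C)c(OCOC)c(CC=C(C)C)c1 | intermediate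
15 | carbon monoxide | [C-]#[O+] | starting material
16 | 1-[2-hydroxy-4-(methoxymethoxy)-3-prenylphenyl]-3-[4-(methoxymethoxy)-3,5-diprenylphenyl]prop-2-yn-1-one (ynone, not isolated) | O=C(C#Cc1cc(CC=C(C)C)c(OCOC)c(CC=C(C)C)c1)c1ccc(OCOC)c(CC=C(C)C)c1O | intermediate
17 | (E)-3-(diethylamino)-1-[2-hydroxy-4-(methoxymethoxy)-3-prenylphenyl]-3-[4-(methoxymethoxy)-3,5-diprenylphenyl]prop-2-en-1-one (enaminone, not isolated) | O=C(/C=C(/N(CC)CC)c1cc(CC=C(C)C)c(OCOC)c(CC=C(C)C)c1)c1ccc(OCOC)c(CC=C(C)C)c1O | intermediate
18 | 7-(methoxymethoxy)-2-[4-(methoxymethoxy)-3,5-diprenylphenyl]-8-prenyl-4H-chromen-4-one (achiral flavone) | CC(C)=CCc1cc(-c2cc(=O)c3ccc(OCOC)c(CC=C(C)C)c3o2)cc(CC=C(C)C)c1OCOC | intermediate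
19 | (2S)-4-{[diethoxy(methyl)silyl]oxy}-7-(methoxymethoxy)-2-[4-(methoxymethoxy)-3,5-diprenylphenyl]-8-prenyl-2H-chromene (silyl enol ether, not isolated) | CC(C)=CCc1cc([C@H]2Oc3c(ccc(OCOC)c3CC=C(C)C)C(O[Si](C)(OCC)OCC)=C2)cc(CC=C(C)C)c1OCOC | intermediate
20 | (2S)-7-(methoxymethoxy)-2-[4-(methoxymethoxy)-3,5-diprenylphenyl]-8-prenylchroman-4-one | CC(C)=CCc1cc([C@H]2Oc3c(ccc(OCOC)c3CC=C(C)C)C(=O)C2)cc(CC=C(C)C)c1OCOC | intermediate
21 | sodium (2S)-7-(methoxymethoxy)-2-[4-(methoxymethoxy)-3,5-diprenylphenyl]-8-prenyl-2H-chromen-4-olate (enolate, not isolated) | CC(C)=CCc1cc([C@H]2Oc3c(ccc(OCOC)c3CC=C(C)C)C([O-])=C2)cc(CC=C(C)C)c1OCOC.[Na+] | intermediate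
22 | (2R,3R)-3-hydroxy-7-(methoxymethoxy)-2-[4-(methoxymethoxy)-3,5-diprenylphenyl]-8-prenylchroman-4-one (2-aryl and 3-OH trans) | CC(C)=CCc1cc([C@H]2Oc3c(ccc(OCOC)c3CC=C(C)C)C(=O)[C@@H]2O)cc(CC=C(C)C)c1OCOC | intermediate
23 | (2R,3R)-3,7-dihydroxy-2-(4-hydroxy-3,5-diprenylphenyl)-8-prenylchroman-4-one (CNP0316331.1) | CC(C)=CCc1cc([C@H]2Oc3c(ccc(O)c3CC=C(C)C)C(=O)[C@@H]2O)cc(CC=C(C)C)c1O | target

Total step count: 12.
Longest linear sequence: 9 steps (steps 1–5, then 9–12); the ring B alkyne is made in 3 steps (6–8) and joins at step 9.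

Steps most likely to fail

Step 9. The acylpalladium intermediate may be bypassed (direct alkynylation without CO uptake, leading on to a benzofuran), intercepted by the amine (amide formation), or the ynone may close in the 5-exo sense. The fallback separates bond formation from ring closure; it sets out from 8 and returns at 18. Phenol 8 would be acetylated (Ac2O, pyridine) to 6-iodo-3-(methoxymethoxy)-2-prenylphenyl acetate F1. A room-temperature carbonylative Sonogashira coupling of F1 with 14 (PdCl2(PPh3)2, Et3N, CO 1 atm, THF) should then stop at the isolable 2-[3-(4-(methoxymethoxy)-3,5-diprenylphenyl)prop-2-ynoyl]-5-(methoxymethoxy)-6-prenylphenyl acetate F2, because no free phenol is present. Treating F2 with Et2NH in EtOH at 40 °C would remove the acetate by aminolysis and close the ring 6-endo through the enaminone to give 18.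

Step 10. The chiral ligand may discriminate poorly between the two faces of the hindered, electron-rich C2, giving low enantiomeric purity. The fallback replaces catalyst control by a kinetic resolution; it sets out from 18 and returns at 20. Flavone 18 would be reduced without stereocontrol (Cu(OAc)2, 1,2-bis(diphenylphosphino)benzene, (EtO)2MeSiH, toluene; 1 M HCl work-up) to racemic 7-(methoxymethoxy)-2-[4-(methoxymethoxy)-3,5-diprenylphenyl]-8-prenylchroman-4-one F3. F3 would then be resolved by asymmetric transfer hydrogenation (RuCl(p-cymene)[(R,R)-TsDPEN], HCO2H/Et3N, EtOAc, rt, stopped near half conversion). The (2R)-ketone is reduced to (2R,4R)-7-(methoxymethoxy)-2-[4-(methoxymethoxy)-3,5-diprenylphenyl]-8-prenylchroman-4-ol F4, which is removed by chromatography, and the unreacted (2S)-ketone is 20.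

Step 11. The free enolate may open ring C by β-elimination of the phenoxide (which erodes the C2 configuration), or oxygen transfer may be poorly face-selective. The fallback avoids a metal enolate; it sets out from 20 and returns at 22. Flavanone 20 would be silylated under soft-enolisation conditions (TMSOTf, Et3N, CH2Cl2, −20 °C) to (2S)-7-(methoxymethoxy)-2-[4-(methoxymethoxy)-3,5-diprenylphenyl]-8-prenyl-4-(trimethylsilyloxy)-2H-chromene F5. A Rubottom oxidation of F5 with one equivalent of dimethyldioxirane (acetone/CH2Cl2, −78 °C) should epoxidise the silyl enol ether, which is far more nucleophilic than the prenyl alkenes, on the face anti to the 2-aryl group. Citric acid work-up removes the silyl group and returns 22.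

Further compounds
F1 | step 9 | 6-iodo-3-(methoxymethoxy)-2-prenylphenyl acetate | CC(=O)Oc1c(I)ccc(OCOC)c1CC=C(C)C
F2 | step 9 | 2-[3-(4-(methoxymethoxy)-3,5-diprenylphenyl)prop-2-ynoyl]-5-(methoxymethoxy)-6-prenylphenyl acetate | CC(=O)Oc1c(C(=O)C#Cc2cc(CC=C(C)C)c(OCOC)c(CC=C(C)C)c2)ccc(OCOC)c1CC=C(C)C
F3 | step 10 | racemic 7-(methoxymethoxy)-2-[4-(methoxymethoxy)-3,5-diprenylphenyl]-8-prenylchroman-4-one | CC(C)=CCc1cc(C2Oc3c(ccc(OCOC)c3CC=C(C)C)C(=O)C2)cc(CC=C(C)C)c1OCOC
F4 | step 10 | (2R,4R)-7-(methoxymethoxy)-2-[4-(methoxymethoxy)-3,5-diprenylphenyl]-8-prenylchroman-4-ol (2,4-cis) | CC(C)=CCc1cc([C@@H]2Oc3c(ccc(OCOC)c3CC=C(C)C)[C@H](O)C2)cc(CC=C(C)C)c1OCOC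
F5 | step 11 | (2S)-7-(methoxymethoxy)-2-[4-(methoxymethoxy)-3,5-diprenylphenyl]-8-prenyl-4-(trimethylsilyloxy)-2H-chromene | CC(C)=CCc1cc([C@H]2Oc3c(ccc(OCOC)c3CC=C(C)C)C(O[Si](C)(C)C)=C2)cc(CC=C(C)C)c1OCOC
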